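**Plan**

- The target is 11-(2-hydroxyphenyl)-1-(2,4,6-trihydroxyphenyl)undecan-1-one; ring A is the phloroglucinol ring and ring B the ortho-alkylphenol, numbered C1'' (chain) to C6'' with the hydroxyl on C2''.
- Enabling feature: in ring B the chain carbon C1'' and the oxygenated C2'' are neighbours and C3''–C6'' carry only hydrogen. C6''=C1''–C2''=C3'' can therefore come from a 2-silyloxy-3-alkylbuta-1,3-diene and C4''–C5'' from an acetylene equivalent.
- Retrosynthetic cuts, in order: the four O-protecting groups; C3''–C4'' and C5''–C6'' of ring B ((4+2) with an alkynyl sulfone); the enol O–Si bond; the C=CH2 bond (formaldehyde) together with a C–CO2 bond; the bond from the chain to an acetoacetate carbon; the ring A–C(=O) bond.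
- Forward: ring A is bought as its trimethyl ether and acylated with the C11 bromo acid. The chain is extended by acetoacetate alkylation, methylenated and converted into the silyloxydiene. Ring B is then built by cycloaddition and sulfinate elimination, and fluoride followed by BBr3 frees the four phenols.
- Stereochemistry: the target has no stereocentre and no stereogenic double bond. The stereocentres that appear on the way (C2 of the acetoacetate derivatives, C5'' of the allylic sulfone) are racemic and are erased.

Key step: step 5

Remark on the chemistry: the cycloadduct is drawn with the sulfonyl group on C5'' (para to the silyloxy group), the orientation expected from the diene polarisation; the other orientation would give the same arene.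

**Route**

Step 1
Reactants: 1 11-bromoundecanoic acid; 2 1,3,5-trimethoxybenzene
Product: 4 11-bromo-1-(2,4,6-trimethoxyphenyl)undecan-1-one, via 11-bromoundecanoyl chloride 3 (not isolated)
Conditions: (COCl)2, DMF (cat.), CH2Cl2, 0 °C → rt; evaporate; then 2 (1.0 equiv), AlCl3 (1.1 equiv), CH2Cl2, −10 → 0 °C; cold 1 M HCl
Reagents that add atoms: oxalyl chloride, O=C(Cl)C(Cl)=O (supplies only the chlorine of 3, which leaves again as HCl)
Why: Friedel–Crafts acylation: the acid chloride gives with AlCl3 an acylium ion that attacks the strongly activated arene, whose three free positions are equivalent so that only one ketone can form, while low temperature and short contact should spare the ortho methyl ethers and the primary bromide, and the twisted, deactivated product should not be acylated again.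

Step 2
Reactants: 4 11-bromo-1-(2,4,6-trimethoxyphenyl)undecan-1-one; 5 methyl acetoacetate
Product: 6 methyl 2-acetyl-13-oxo-13-(2,4,6-trimethoxyphenyl)tridecanoate (racemic)
Conditions: 5 (2.5 equiv), K2CO3, DMF, 60 °C
Reagents that add atoms: none
Why: Acetoacetic ester alkylation: the potassium enolate of 5 displaces the primary bromide by SN2 at carbon, K2CO3 being too weak to enolise the aryl ketone and the excess of 5 holding back dialkylation; the new stereocentre at C2 forms racemic and is erased in step 3.

Step 3
Reactants: 6 methyl 2-acetyl-13-oxo-13-(2,4,6-trimethoxyphenyl)tridecanoate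
Product: 9 12-methylidene-1-(2,4,6-trimethoxyphenyl)tetradecane-1,13-dione, via the β-keto acid 7 (not isolated), via the Mannich base 8 (not isolated)
Conditions: KOH, THF/MeOH/H2O, 0 °C → rt; AcOH to pH ≈ 6, 0 °C; then Et2NH, 37% aq. HCHO, rt → 50 °C
Reagents that add atoms: formaldehyde, C=O (the methylidene carbon); diethylamine, CCNCC (present only in 8 and released again)
Why: Saponification followed by decarboxylative Mannich methylenation: cold dilute KOH should hydrolyse the methyl ester without retro-Claisen cleavage, the β-keto acid is aminomethylated at C2 by the iminium ion from formaldehyde and diethylamine, and the resulting β-amino acid loses CO2 and the amine in a decarboxylative elimination to give the 1,1-disubstituted enone, the non-activated CH2 next to the hindered aryl ketone staying untouched.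

Step 4
Reactants: 9 12-methylidene-1-(2,4,6-trimethoxyphenyl)tetradecane-1,13-dione
Product: 10 13-[tert-butyl(dimethyl)silyl]oxy-12-methylidene-1-(2,4,6-trimethoxyphenyl)tetradec-13-en-1-one
Conditions: TBSOTf (1.05 equiv), Et3N (1.5 equiv), CH2Cl2, −78 → 0 °C; pentane/aq. NaHCO3 work-up; filtration through Et3N-deactivated silica
Reagents that add atoms: tert-butyldimethylsilyl trifluoromethanesulfonate, CC(C)(C)[Si](C)(C)OS(=O)(=O)C(F)(F)F
Why: Silyl enol ether formation by soft enolisation: the unhindered enone carbonyl is silylated on oxygen and Et3N removes a proton from the methyl group, the only position whose loss gives a neutral dienol ether, whereas the aryl ketone, twisted out of conjugation, shielded by two ortho methoxy groups and carrying only a secondary α-CH2, should react more slowly with one equivalent of the bulky silyl triflate at low temperature.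

Step 5
Reactants: 10 13-[tert-butyl(dimethyl)silyl]oxy-12-methylidene-1-(2,4,6-trimethoxyphenyl)tetradec-13-en-1-one; 11 ethynyl p-tolyl sulfone
Product: 14 11-[2-(tert-butyldimethylsilyloxy)phenyl]-1-(2,4,6-trimethoxyphenyl)undecan-1-one, via the sulfonylcyclohexa-1,4-diene cycloadduct 12 (not isolated), via the allylic sulfone 13 (not isolated)
Conditions: 11 (1.3 equiv), PhMe, 80 °C; then DBU (2.5 equiv), rt → 50 °C
Reagents that add atoms: none
Why: The electron-rich diene of 10, held close to s-cis by its 2,3-disubstitution, and the electron-poor alkyne of 11 combine in a concerted, normal-electron-demand (4+2) cycloaddition that forms C3''–C4'' and C5''–C6''. Ring B thus closes in an intermolecular Diels–Alder mode, both diene termini bonding to the two alkyne carbons at once, and appears first as the six-membered cyclohexa-1,4-diene 12. DBU then removes the doubly allylic C3''–H, which is γ to the sulfone, reprotonation at C5'' gives the allylic sulfone 13, and E1cB loss of p-toluenesulfinate across C5''–C6'' aromatises the ring to the aryl silyl ether. The closest known reaction type is the Diels–Alder reaction of 2-silyloxybuta-1,3-dienes with alkynyl sulfones as acetylene equivalents followed by base-induced loss of sulfinic acid. No stereocentre survives, since the only one formed, C5'' of 13, is racemic and is destroyed by the elimination. The step needs only chemoselectivity for the diene over the aryl ketone, which the ketone secures by not being a dienophile, and no regiocontrol, because either orientation of the sulfonyl group collapses to the same arene; DBU is added only after the cycloaddition so that it meets little free alkynyl sulfone.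

Step 6
Reactants: 14 11-[2-(tert-butyldimethylsilyloxy)phenyl]-1-(2,4,6-trimethoxyphenyl)undecan-1-one
Product: 15 11-(2-hydroxyphenyl)-1-(2,4,6-trimethoxyphenyl)undecan-1-one
Conditions: Bu4NF (1.2 equiv), AcOH (1.2 equiv), THF, 0 °C → rt
Reagents that add atoms: none
Why: Fluoride-mediated desilylation: fluoride attacks silicon and expels the phenoxide, a good leaving group, so the aryl silyl ether should cleave quickly, while the acetic acid buffer protonates the phenoxide and keeps the enolisable ketone out of base-induced side reactions.

Step 7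
Reactants: 15 11-(2-hydroxyphenyl)-1-(2,4,6-trimethoxyphenyl)undecan-1-one
Product: 16 11-(2-hydroxyphenyl)-1-(2,4,6-trihydroxyphenyl)undecan-1-one
Conditions: BBr3 (8 equiv), CH2Cl2, −78 °C → rt; then ice-water
Reagents that add atoms: none
Why: Lewis-acid cleavage of aryl methyl ethers with BBr3: boron binds each ether oxygen and bromide removes the methyl group by SN2 as bromomethane, the two ortho methoxy groups being helped by chelation to the ketone and the para one by excess reagent at room temperature, and hydrolysis of the B–O bonds on work-up should release the phenols without touching the saturated chain or the ketone.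

**Compound list**

1 | 11-bromoundecanoic acid | OC(=O)CCCCCCCCCCBr | starting material
2 | 1,3,5-trimethoxybenzene | COc1cc(OC)cc(OC)c1 | starting material
3 | 11-bromoundecanoyl chloride | O=C(Cl)CCCCCCCCCCBr | intermediate (not isolated)
4 | 11-bromo-1-(2,4,6-trimethoxyphenyl)undecan-1-one | BrCCCCCCCCCCC(=O)c1c(OC)cc(OC)cc1OC | intermediate
5 | methyl acetoacetate | COC(=O)CC(C)=O | starting material
6 | methyl 2-acetyl-13-oxo-13-(2,4,6-trimethoxyphenyl)tridecanoate (racemic) | COC(=O)C(C(C)=O)CCCCCCCCCCC(=O)c1c(OC)cc(OC)cc1OC | intermediate
7 | 2-acetyl-13-oxo-13-(2,4,6-trimethoxyphenyl)tridecanoic acid (racemic; the β-keto acid) | OC(=O)C(C(C)=O)CCCCCCCCCCC(=O)c1c(OC)cc(OC)cc1OC | intermediate (not isolated)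
8 | 2-acetyl-2-[(diethylamino)methyl]-13-oxo-13-(2,4,6-trimethoxyphenyl)tridecanoic acid (racemic; the Mannich base) | CCN(CC)CC(C(C)=O)(C(O)=O)CCCCCCCCCCC(=O)c1c(OC)cc(OC)cc1OC | intermediate (not isolated)
9 | 12-methylidene-1-(2,4,6-trimethoxyphenyl)tetradecane-1,13-dione | CC(=O)C(=C)CCCCCCCCCCC(=O)c1c(OC)cc(OC)cc1OC | intermediate
10 | 13-[tert-butyl(dimethyl)silyl]oxy-12-methylidene-1-(2,4,6-trimethoxyphenyl)tetradec-13-en-1-one | C=C(O[Si](C)(C)C(C)(C)C)C(=C)CCCCCCCCCCC(=O)c1c(OC)cc(OC)cc1OC | intermediate
11 | ethynyl p-tolyl sulfone (1-ethynylsulfonyl-4-methylbenzene) | C#CS(=O)(=O)c1ccc(C)cc1 | starting material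
12 | 11-[2-(tert-butyldimethylsilyloxy)-5-(4-methylbenzenesulfonyl)cyclohexa-1,4-dien-1-yl]-1-(2,4,6-trimethoxyphenyl)undecan-1-one | CC(C)(C)[Si](C)(C)OC1=C(CCCCCCCCCCC(=O)c2c(OC)cc(OC)cc2OC)CC(S(=O)(=O)c2ccc(C)cc2)=CC1 | intermediate (not isolated)
13 | 11-[2-(tert-butyldimethylsilyloxy)-5-(4-methylbenzenesulfonyl)cyclohexa-1,3-dien-1-yl]-1-(2,4,6-trimethoxyphenyl)undecan-1-one (racemic at C5 of the ring) | CC(C)(C)[Si](C)(C)OC1=C(CCCCCCCCCCC(=O)c2c(OC)cc(OC)cc2OC)CC(S(=O)(=O)c2ccc(C)cc2)C=C1 | intermediate (not isolated)
14 | 11-[2-(tert-butyldimethylsilyloxy)phenyl]-1-(2,4,6-trimethoxyphenyl)undecan-1-one | CC(C)(C)[Si](C)(C)Oc1ccccc1CCCCCCCCCCC(=O)c1c(OC)cc(OC)cc1OC | intermediate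
15 | 11-(2-hydroxyphenyl)-1-(2,4,6-trimethoxyphenyl)undecan-1-one | Oc1ccccc1CCCCCCCCCCC(=O)c1c(OC)cc(OC)cc1OC | intermediate
16 | 11-(2-hydroxyphenyl)-1-(2,4,6-trihydroxyphenyl)undecan-1-one (no stereocentre) | Oc1ccccc1CCCCCCCCCCC(=O)c1c(O)cc(O)cc1O | target

**Count and risks**

Total step count: 7. Longest linear sequence: 7 steps (1 → 16); compounds 2, 5 and 11 are bought.

The three steps most likely to fail:

1. Step 4, through loss of chemoselectivity (competing enol silylation at the aryl ketone) and hydrolysis of the labile diene on isolation. The fallback gives up the selectivity and sets out from 9. Both carbonyl groups are silylated on purpose with excess TBSOTf and Et3N (CH2Cl2, 0 °C → rt) to give the bis-silylated diene F1, the aryl ketone now carried as its silyl enol ether, expected mainly Z. Under the conditions of step 5 this should pass through the cycloadduct F2 and the allylic sulfone F3 to the bis-silylated arene F4; the hindered trisubstituted enol ether is not a diene and should not engage the sulfone. Excess Bu4NF/AcOH in THF then removes both silyl groups, and the route is rejoined at 15.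

2. Step 5, where oligomerisation of the alkynyl sulfone or hydrolysis of the diene may outrun the cycloaddition, or the elimination may stall at the vinyl sulfone stage. The fallback takes ring B from a bought arene and sets out from 4. Zinc insertion (Zn dust, LiCl, THF, 50 °C) should give the alkylzinc bromide F5, a reagent class that tolerates ketones. Negishi coupling with purchased (2-bromophenoxy)(tert-butyl)dimethylsilane (Pd(OAc)2, 2-dicyclohexylphosphino-2',6'-dimethoxybiphenyl, THF, 50 °C) would give the aryl silyl ether directly, and the route is rejoined at 14.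

3. Step 3, through decarboxylation of the β-keto acid before aminomethylation, or re-addition of the amine to the enone and its dimerisation. The fallback makes the C=CH2 bond by olefination and sets out from 4. Alkylation of the sodium salt of dimethyl (2-oxopropyl)phosphonate (NaH, DMF, 0 → 60 °C) should give the α-alkylated β-keto phosphonate F6. Horner–Wadsworth–Emmons reaction with 37% aqueous formaldehyde and K2CO3 (THF/H2O, rt) would deliver the enone, and the route is rejoined at 9.

**Further compounds**

F1 | step 4 | (1Z)-1,13-bis(tert-butyldimethylsilyloxy)-12-methylidene-1-(2,4,6-trimethoxyphenyl)tetradeca-1,13-diene | C=C(O[Si](C)(C)C(C)(C)C)C(=C)CCCCCCCCC/C=C(\O[Si](C)(C)C(C)(C)C)c1c(OC)cc(OC)cc1OC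
F2 | step 4 | (1Z)-1-(tert-butyldimethylsilyloxy)-11-[2-(tert-butyldimethylsilyloxy)-5-(4-methylbenzenesulfonyl)cyclohexa-1,4-dien-1-yl]-1-(2,4,6-trimethoxyphenyl)undec-1-ene | CC(C)(C)[Si](C)(C)OC1=C(CCCCCCCCC/C=C(\O[Si](C)(C)C(C)(C)C)c2c(OC)cc(OC)cc2OC)CC(S(=O)(=O)c2ccc(C)cc2)=CC1
F3 | step 4 | (1Z)-1-(tert-butyldimethylsilyloxy)-11-[2-(tert-butyldimethylsilyloxy)-5-(4-methylbenzenesulfonyl)cyclohexa-1,3-dien-1-yl]-1-(2,4,6-trimethoxyphenyl)undec-1-ene (racemic at C5 of the ring) | CC(C)(C)[Si](C)(C)OC1=C(CCCCCCCCC/C=C(\O[Si](C)(C)C(C)(C)C)c2c(OC)cc(OC)cc2OC)CC(S(=O)(=O)c2ccc(C)cc2)C=C1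
F4 | step 4 | (1Z)-1-(tert-butyldimethylsilyloxy)-11-[2-(tert-butyldimethylsilyloxy)phenyl]-1-(2,4,6-trimethoxyphenyl)undec-1-ene | CC(C)(C)[Si](C)(C)Oc1ccccc1CCCCCCCCC/C=C(\O[Si](C)(C)C(C)(C)C)c1c(OC)cc(OC)cc1OC
F5 | step 5 | bromo[11-oxo-11-(2,4,6-trimethoxyphenyl)undecyl]zinc | Br[Zn]CCCCCCCCCCC(=O)c1c(OC)cc(OC)cc1OC
F6 | step 3 | dimethyl [2,14-dioxo-14-(2,4,6-trimethoxyphenyl)tetradecan-3-yl]phosphonate (racemic) | COP(=O)(OC)C(C(C)=O)CCCCCCCCCCC(=O)c1c(OC)cc(OC)cc1OC
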